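# Proposed total synthesis of CNP0222387.1 by decarboxylative ring contraction of a twelve-membered β-keto lactone

## Analysis of the target

The target is a germacranolide. Germacrane numbering is used for every compound below.

- Ring A is the ten-membered carbocycle C1–C10: C1 = CH(OH), C2 and C3 = CH2, C4 (bearing methyl C15) and C5 = the epoxide carbons, C6 = lactone O–CH, C7 = sp2 fusion carbon, C8 = CH–O-tigloyl, C9=C10 with methyl C14 on C10.
- Ring B is the butenolide O–C6–C7=C11–C12(=O), with C13H2–OAc on C11, fused to ring A at C6–C7. Ring C is the C4–C5 oxirane.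

It has five stereocentres (1S,4R,5R,6S,8S), a Z-trisubstituted C9=C10 alkene, a trans epoxide (C3 and C6 trans) and an E-configured tiglate. The epoxide oxygen at C5 and the lactone oxygen at C6 are threo. The C6 and C8 oxygens are 1,3-syn across the sp2 carbon C7, so C5–C9 is a pseudo-meso, 2,4-dioxygenated five-carbon unit.

The feature the strategy is built on is the ring-A segment C1(O)–C2H2–C3H2–C4(CH3)–C5. With C1 taken back to a ketone and the oxirane to its E-olefin, this is a γ,δ-unsaturated ketone, the product pattern of an allyl transfer to an enolate. C2–C3 is the only bond of ring A that lies between a carbonyl-derived carbon and an allylic terminus.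

Sensitive points:
- C6–H is the γ-hydrogen of the butenolide and sits next to the oxirane, so base would open the epoxide by elimination.
- C6, C8 and C13 carry allylic C–O bonds that zerovalent palladium or acid can ionise.
- Acyclic Z-enones with a free C8 hydroxyl dehydrate to furans.
- The C13 acetate is cis to O8 and can migrate.

The synthesis is hard because ring A must hold a Z-trisubstituted alkene and a trans-epoxide at once (no six-membered precursor ring can carry the latter). In addition, the tetrasubstituted C7=C11 alkene carries four different oxygenated arms, and O1, O6, O8 and O13 must each end up in a different state.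

## Retrosynthetic reasoning

**24 to 23.** The C1 carbinol is taken back to the ketone. C1 is flanked by the α-branched alkenyl carbon C10 and the methylene C2, a good substrate for catalyst-controlled reduction, and the free hydroxyl then never needs protection. Keeping C1 as the ketone until the last step also leaves C9=C10 as an electron-poor enone.

**23 to 22.** The two C–O bonds of ring C are cut to give the E-C4=C5 olefin. In 22 this is the only electron-rich alkene; the others are an enone, a butenolide and a tiglate. The forward peracid epoxidation must attack the outer face of the E-olefin, which is the face of the C6 oxygen when C6–H eclipses C15, and this gives the threo (4R,5R,6S) array.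

**22 to 21 to 20.** The tiglate is removed from O8 and replaced by a silyl ether. O8 must stay non-ionisable until the palladium step is over.

**20 to 19 to 16 and 18.** Ring B is opened at C7=C11 (ring-closing metathesis in the forward direction) and at the ester bond O6–C12. This takes C11, C12 and C13, with the acetate already in place, back to the small acid 18 (from 17). Ring A is left with only a methylidene at C7 and a free hydroxyl at C6 (compound 16).

**16 to 15 (key disconnection).** The C2–C3 bond is cut. C2 is reconnected to the C3 oxygen through a carboxyl spacer, giving the twelve-membered β-keto lactone 15. The cut is made here because it turns the hardest ring into an easily closed macrolactone, leaves no activating group to remove, and keeps the E-C4=C5 geometry inside an allyl unit. The forward reaction must ionise the allylic ester, lose the carboxyl carbon, and join C2 to C3 rather than to C5.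

**15 to 13.** The lactone C–O bond is cut to the tert-butyl β-keto ester 13 with a free primary C3 hydroxyl. The forward step goes through the acylketene 14.

**13 to 12 to 11 to 10.** The C1–C2 bond comes from acylation of an acetate enolate by amide 12. The Z-C9=C10 bond comes from a Z-selective olefination at the lactol carbon C9 of 10. That step also releases O6, until then the ring oxygen of the furanose, as the only free secondary hydroxyl.

**10 to 9 to 8 to 7.** O8 is separated from O6 by silylation while O6 is still locked in the furanose ring.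

**7 to 6 to 5.** The E-C4=C5 bond and C3 come from a stabilised Wittig reaction at the C5 aldehyde of 5, followed by reduction.

**5 to 4 to 3 to 2 to 1.** The pseudo-meso C5–C9 unit is mapped onto the hexose skeleton of 1. The anomeric carbon becomes C9; sugar C2 and C4 become C8 and C6, with the configuration that corresponds to 8S and 6S in the target. Sugar C3 becomes C7 (ketone, then methylidene). Sugar C5 becomes C5 after cleavage of the terminal diol.

## Alternatives that were turned down

**Alternative 1: ring-closing metathesis at C9=C10 (the textbook route).** The seco-diene A1 (C8 vinyl carbinol tiglate, C1-silylated C10 isopropenyl carbinol, rings B and C in place) would be closed with a ruthenium carbene to the silyl ether A2 of the target. It was turned down for these reasons: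
- Both alkenes are deactivated and hindered by allylic oxygen, and one is 1,1-disubstituted.
- The ten-membered ring must form against transannular strain, with dimerisation as the easy escape.
- The step sets no stereocentre and builds no part of the chain, so C1, C6 and C8 and every C–C bond of C1–C10 have to be made beforehand. The step count is not lower.

**Alternative 2: Nozaki–Hiyama–Kishi closure at C6–C7 with lactonisation.** The acyclic (Z)-β-iodo enoate epoxy-aldehyde A3 would be treated with CrCl2 and catalytic NiCl2. The vinyl metal at C7 adds to the C6 aldehyde and the alkoxide closes ring B, again giving A2. It was turned down for these reasons: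
- Felkin–Anh addition to a trans-α,β-epoxy aldehyde gives the erythro C5/C6 relation; the target is threo.
- The vinyl chromium at C7 carries the tigloyloxy group on the adjacent carbon C8 and should eliminate to an allene.
- The tetrasubstituted iodoalkene with four different substituents needs its own geometry-controlled synthesis.

**Alternative 3: [2,3]-Wittig ring contraction of a thirteen-membered propargylic allylic ether.** The macrocyclic ether A4 (O bridging C8 and C13; C11≡C7 alkyne) would be deprotonated at C8 and rearranged to the ten-membered allenyl carbinol A5. Cyclocarbonylation with Ru3(CO)12 would then close ring B. The ring contraction itself has close analogy, but it was turned down for these reasons: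
- The bond that is sacrificed is C13–O, so ring B would come out with a C13 methyl group. The acetoxy group would have to be put back by a late allylic oxidation next to three other allylic positions.
- The strongly basic step must also choose between two acidic ether positions.

Key step: step 13

## Route

Remark on the chemistry: lactols 8 and 10 and silyl acetal 9 are anomeric mixtures; C9 carries no descriptor in their SMILES because both anomers converge in step 9.

Step 1
Reactants: 1 1,2:5,6-di-O-isopropylidene-α-D-glucofuranose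
Product: 2 1,2:5,6-di-O-isopropylidene-α-D-ribo-hexofuranos-3-ulose
Conditions: Dess–Martin periodinane, CH2Cl2, rt
Reagents that add atoms: none
Why: Oxidation of the only free (secondary) hydroxyl by a hypervalent iodine reagent; both acetonides are inert and the new ketone carbon is the future C7.

Step 2
Reactants: 2 1,2:5,6-di-O-isopropylidene-α-D-ribo-hexofuranos-3-ulose
Product: 3 3-deoxy-1,2:5,6-di-O-isopropylidene-3-C-methylidene-α-D-ribo-hexofuranose
Conditions: Ph3PCH3Br, KOtBu, THF, 0 °C to rt
Reagents that add atoms: methyltriphenylphosphonium bromide, [Br-].C[P+](c1ccccc1)(c1ccccc1)c1ccccc1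
Why: Wittig methylenation of the reactive 3-ulose; the methylidene masks C7 as an sp2 carbon that survives all later base, hydride and palladium steps and is the metathesis partner in step 16.

Step 3
Reactants: 3 3-deoxy-1,2:5,6-di-O-isopropylidene-3-C-methylidene-α-D-ribo-hexofuranose
Product: 5 (3aR,5S,6aR)-2,2-dimethyl-6-methylidenetetrahydrofuro[2,3-d][1,3]dioxole-5-carbaldehyde, via diol 4 (not isolated)
Conditions: H5IO6, EtOAc, rt
Reagents that add atoms: none
Why: Periodic acid hydrolyses the more labile terminal acetonide and cleaves the resulting glycol in one pot, so sugar C5 becomes the aldehyde carbon C5; the aldehyde is used at once because C6–H is both α to the carbonyl and allylic.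

Step 4
Reactants: 5 (3aR,5S,6aR)-2,2-dimethyl-6-methylidenetetrahydrofuro[2,3-d][1,3]dioxole-5-carbaldehyde
Product: 6 ethyl (2E)-2-methyl-3-[(3aR,5R,6aR)-2,2-dimethyl-6-methylidenetetrahydrofuro[2,3-d][1,3]dioxol-5-yl]prop-2-enoate
Conditions: Ph3P=C(CH3)CO2Et, CH2Cl2, 0 °C to rt
Reagents that add atoms: ethyl 2-(triphenyl-λ5-phosphanylidene)propanoate, CCOC(=O)C(C)=P(c1ccccc1)(c1ccccc1)c1ccccc1
Why: Wittig olefination with an α-methyl stabilised ylide under neutral conditions should give the E-trisubstituted C4=C5 enoate (C3 trans to C6) without epimerising C6.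

Step 5
Reactants: 6 ethyl (2E)-2-methyl-3-[(3aR,5R,6aR)-2,2-dimethyl-6-methylidenetetrahydrofuro[2,3-d][1,3]dioxol-5-yl]prop-2-enoate
Product: 7 (2E)-2-methyl-3-[(3aR,5R,6aR)-2,2-dimethyl-6-methylidenetetrahydrofuro[2,3-d][1,3]dioxol-5-yl]prop-2-en-1-ol
Conditions: iBu2AlH, CH2Cl2, −78 °C
Reagents that add atoms: none
Why: 1,2-Reduction of the enoate to the primary allylic alcohol (C3–OH), the oxygen that later carries the β-keto ester tether; acetal and alkenes are untouched.

Step 6
Reactants: 7 (2E)-2-methyl-3-[(3aR,5R,6aR)-2,2-dimethyl-6-methylidenetetrahydrofuro[2,3-d][1,3]dioxol-5-yl]prop-2-en-1-ol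
Product: 8 (3R,5R)-5-[(1E)-3-hydroxy-2-methylprop-1-en-1-yl]-4-methylideneoxolane-2,3-diol (anomeric mixture)
Conditions: AcOH/H2O (4:1), 60 °C
Reagents that add atoms: none
Why: Mild aqueous acid hydrolyses the 1,2-acetonide at its ketal carbon; this frees O8 and the anomeric hydroxyl while O6 stays locked as the furanose ring oxygen.

Step 7
Reactants: 8 (3R,5R)-5-[(1E)-3-hydroxy-2-methylprop-1-en-1-yl]-4-methylideneoxolane-2,3-diol
Product: 9 (3R,5R)-2,3-bis[(tert-butyldimethylsilyl)oxy]-5-[(1E)-3-[(tert-butyldimethylsilyl)oxy]-2-methylprop-1-en-1-yl]-4-methylideneoxolane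
Conditions: TBSCl, imidazole, DMF, rt
Reagents that add atoms: tert-butyldimethylsilyl chloride, CC(C)(C)[Si](C)(C)Cl
Why: Exhaustive silylation is the reliable way to place a silyl ether on the hindered secondary O8; the two extra silyl groups are removed selectively in the next step.

Step 8
Reactants: 9 (3R,5R)-2,3-bis[(tert-butyldimethylsilyl)oxy]-5-[(1E)-3-[(tert-butyldimethylsilyl)oxy]-2-methylprop-1-en-1-yl]-4-methylideneoxolane
Product: 10 (3R,5R)-3-[(tert-butyldimethylsilyl)oxy]-5-[(1E)-3-hydroxy-2-methylprop-1-en-1-yl]-4-methylideneoxolan-2-ol (anomeric mixture)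
Conditions: HF·pyridine, pyridine, THF, 0 °C
Reagents that add atoms: none
Why: Buffered fluoride should cleave the acetal-type anomeric silyl ether and the primary allylic silyl ether much faster than the secondary C8 ether, which is flanked by the anomeric carbon and the methylidene; the net result of steps 7 and 8 is protection of O8 alone.

Step 9
Reactants: 10 (3R,5R)-3-[(tert-butyldimethylsilyl)oxy]-5-[(1E)-3-hydroxy-2-methylprop-1-en-1-yl]-4-methylideneoxolan-2-ol
Product: 11 ethyl (2Z,4S,6R,7E)-4-[(tert-butyldimethylsilyl)oxy]-6,9-dihydroxy-2,8-dimethyl-5-methylidenenona-2,7-dienoate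
Conditions: ethyl 2-[bis(2,2,2-trifluoroethoxy)phosphoryl]propanoate, KN(SiMe3)2 (3 equiv), 18-crown-6, THF, −78 to −40 °C
Reagents that add atoms: ethyl 2-[bis(2,2,2-trifluoroethoxy)phosphoryl]propanoate, CCOC(=O)C(C)P(=O)(OCC(F)(F)F)OCC(F)(F)F
Why: Still–Gennari olefination of the open-chain aldehyde form of the lactol should give the Z-trisubstituted C9=C10 enoate (C8 cis to C1) under kinetic control; ring opening releases O6 as the only free secondary hydroxyl, and with O8 silylated no butenolide can form at this end.

Step 10
Reactants: 11 ethyl (2Z,4S,6R,7E)-4-[(tert-butyldimethylsilyl)oxy]-6,9-dihydroxy-2,8-dimethyl-5-methylidenenona-2,7-dienoate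
Product: 12 (2Z,4S,6R,7E)-4-[(tert-butyldimethylsilyl)oxy]-6,9-dihydroxy-N-methoxy-N,2,8-trimethyl-5-methylidenenona-2,7-dienamide
Conditions: MeNH(OMe)·HCl, iPrMgCl (excess), THF, −20 to 0 °C
Reagents that add atoms: N,O-dimethylhydroxylamine hydrochloride, Cl.CNOC
Why: Weinreb amide formation with a magnesium amide, which is not basic enough to deprotonate C8–H; the free hydroxyls are carried as magnesium alkoxides and the Z geometry is kept.

Step 11
Reactants: 12 (2Z,4S,6R,7E)-4-[(tert-butyldimethylsilyl)oxy]-6,9-dihydroxy-N-methoxy-N,2,8-trimethyl-5-methylidenenona-2,7-dienamide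
Product: 13 tert-butyl (4Z,6S,8R,9E)-6-[(tert-butyldimethylsilyl)oxy]-8,11-dihydroxy-4,10-dimethyl-7-methylidene-3-oxoundeca-4,9-dienoate
Conditions: tert-butyl acetate, LiN(iPr)2 (excess), THF, −78 °C; then aqueous NH4Cl
Reagents that add atoms: tert-butyl acetate, CC(=O)OC(C)(C)C
Why: Claisen-type acylation of the lithium ester enolate by the Weinreb amide stops at the ketone stage through the chelated tetrahedral intermediate; this creates the C1–C2 bond and the C1 ketone, and the product is shielded from further base as its β-keto ester enolate.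

Step 12
Reactants: 13 tert-butyl (4Z,6S,8R,9E)-6-[(tert-butyldimethylsilyl)oxy]-8,11-dihydroxy-4,10-dimethyl-7-methylidene-3-oxoundeca-4,9-dienoate
Product: 15 (5Z,7S,9R,10E)-7-[(tert-butyldimethylsilyl)oxy]-9-hydroxy-5,11-dimethyl-8-methylidene-1-oxacyclododeca-5,10-diene-2,4-dione, via acylketene 14 (not isolated)
Conditions: toluene, 110 °C, slow addition at high dilution
Reagents that add atoms: none
Why: Thermal loss of tert-butanol from the β-keto ester gives an acylketene that is trapped intramolecularly (acylketene macrolactonisation); the unhindered primary C3 hydroxyl closes the twelve-membered ring, whereas the hindered secondary C6 hydroxyl would have to close a nine-membered ring.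

Step 13
Reactants: 15 (5Z,7S,9R,10E)-7-[(tert-butyldimethylsilyl)oxy]-9-hydroxy-5,11-dimethyl-8-methylidene-1-oxacyclododeca-5,10-diene-2,4-dione
Product: 16 (2Z,4S,6R,7E)-4-[(tert-butyldimethylsilyl)oxy]-6-hydroxy-2,8-dimethyl-5-methylidenecyclodeca-2,7-dien-1-one
Conditions: Pd(PPh3)4 (10 mol %), THF, 25–40 °C, dilute
Reagents that add atoms: none
Why: Proposed new method: zerovalent palladium should ionise the only allylic ester of 15 (the C3–O bond) to a syn-configured π-allyl complex spanning C3–C4–C5 that stays tied to the β-keto carboxylate through C6–C10; loss of the carboxyl carbon then gives the enolate of the C1 ketone as a contact ion pair, and bond formation between C2 and the unsubstituted allyl terminus C3 contracts the twelve-membered lactone to ring A. The closest known reaction type is the palladium-catalysed decarboxylative allylation of allyl β-keto esters (the catalytic Carroll reaction, which converts geranyl-type acetoacetates into linear E-configured γ,δ-unsaturated ketones), together with intramolecular π-allylpalladium alkylations that close medium and large carbocycles; what is new is that the ester tether is itself the ring, so the macrocycle contracts. Ring A closes in the ten-membered mode by attack at C3, which places all three allyl carbons in the ring; the eight-membered mode (attack at C5, leaving an exocyclic isopropenyl group) is disfavoured because C5 is the substituted terminus and has the C6 carbinol next to it, the same bias that sends nucleophiles to the distal terminus of vinyl-epoxide-derived π-allyl complexes. No stereocentre is formed and C6 and C8 are not touched; the E geometry of C4=C5 is kept because the syn π-allyl is captured before syn–anti isomerisation, and the Z-C9=C10 enone is a spectator. The step needs chemoselective ionisation, secured because O6 is a free hydroxyl, O8 a silyl ether and no other allylic ester is present. It needs C- rather than O-allylation, and an O-allyl enol ether would re-ionise and funnel to the ketone. It needs capture within the ion pair rather than protonation or dimerisation, which the covalent tether and dilution favour.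

Step 14
Reactants: 17 2-(bromomethyl)prop-2-enoic acid
Product: 18 2-[(acetyloxy)methyl]prop-2-enoic acid
Conditions: KOAc (excess), AcOH, 60 °C
Reagents that add atoms: potassium acetate, [K+].CC([O-])=O
Why: Allylic substitution of the activated bromide by acetate (direct and conjugate displacement give the same product); excess acetate in acetic acid suppresses self-alkylation of the acid.

Step 15
Reactants: 16 (2Z,4S,6R,7E)-4-[(tert-butyldimethylsilyl)oxy]-6-hydroxy-2,8-dimethyl-5-methylidenecyclodeca-2,7-dien-1-one; 18 2-[(acetyloxy)methyl]prop-2-enoic acid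
Product: 19 (1R,2E,7Z,9S)-9-[(tert-butyldimethylsilyl)oxy]-3,7-dimethyl-10-methylidene-6-oxocyclodeca-2,7-dien-1-yl 2-[(acetyloxy)methyl]prop-2-enoate
Conditions: N,N'-diisopropylcarbodiimide, DMAP (cat.), CH2Cl2, 0 °C to rt
Reagents that add atoms: none
Why: Steglich esterification of the only free hydroxyl (O6); any reversible conjugate displacement of the allylic acetate by DMAP is degenerate, and the allylic acetate is harmless now that the palladium step is past.

Step 16
Reactants: 19 (1R,2E,7Z,9S)-9-[(tert-butyldimethylsilyl)oxy]-3,7-dimethyl-10-methylidene-6-oxocyclodeca-2,7-dien-1-yl 2-[(acetyloxy)methyl]prop-2-enoate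
Product: 20 (4E,9Z,6R,8S)-13-acetoxy-8-[(tert-butyldimethylsilyl)oxy]-1-oxogermacra-4,7(11),9-trien-12,6-olide
Conditions: second-generation Hoveyda–Grubbs catalyst RuCl2(H2IMes)(=CH–C6H4-2-OiPr) (10–20 mol %), toluene, 80 °C, argon sparge
Reagents that add atoms: none
Why: Ring-closing metathesis between the C7 methylidene and the acrylate closes ring B and forms the tetrasubstituted C7=C11 bond; the five-membered ring fixes C12 cis to C6 and C13 cis to C8, and the trisubstituted C4=C5 and C9=C10 alkenes are too hindered to compete.

Step 17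
Reactants: 20 (4E,9Z,6R,8S)-13-acetoxy-8-[(tert-butyldimethylsilyl)oxy]-1-oxogermacra-4,7(11),9-trien-12,6-olide
Product: 21 (4E,9Z,6R,8S)-13-acetoxy-8-hydroxy-1-oxogermacra-4,7(11),9-trien-12,6-olide
Conditions: HF·pyridine, pyridine, THF, 0 °C to rt
Reagents that add atoms: none
Why: Acidic fluoride removes the secondary silyl ether without touching the acetate, the butenolide or its base-labile C6–H; dehydration of the Z-γ-hydroxy enone to a furan is blocked because the furan would bridge ring A at C8 and C1.

Step 18
Reactants: 21 (4E,9Z,6R,8S)-13-acetoxy-8-hydroxy-1-oxogermacra-4,7(11),9-trien-12,6-olide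
Product: 22 (4E,9Z,6R,8S)-13-acetoxy-1-oxo-8-[(2E)-2-methylbut-2-enoyloxy]germacra-4,7(11),9-trien-12,6-olide
Conditions: (E)-2-methylbut-2-enoyl chloride, pyridine, DMAP (cat.), CH2Cl2, 0 °C
Reagents that add atoms: (E)-2-methylbut-2-enoyl chloride, C/C=C(\C)C(Cl)=O
Why: Acylation of the single free hydroxyl with the configurationally stable E acid chloride; the alcohol is not deprotonated under these conditions, which keeps migration of the cis C13 acetate slow.

Step 19
Reactants: 22 (4E,9Z,6R,8S)-13-acetoxy-1-oxo-8-[(2E)-2-methylbut-2-enoyloxy]germacra-4,7(11),9-trien-12,6-olide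
Product: 23 (9Z,4R,5R,6S,8S)-13-acetoxy-4,5-epoxy-1-oxo-8-[(2E)-2-methylbut-2-enoyloxy]germacra-7(11),9-dien-12,6-olide
Conditions: mCPBA, NaHCO3, CH2Cl2, 0 °C
Reagents that add atoms: 3-chloroperoxybenzoic acid, OOC(=O)c1cccc(Cl)c1
Why: Prilezhaev epoxidation of the only electron-rich alkene (C4=C5; the other three are conjugated to carbonyl groups) from the outer face of the E-olefin; with C6–H eclipsing methyl C15 (1,3-allylic strain) that face is the one bearing the C6 oxygen, which gives the threo (4R,5R) oxirane.

Step 20
Reactants: 23 (9Z,4R,5R,6S,8S)-13-acetoxy-4,5-epoxy-1-oxo-8-[(2E)-2-methylbut-2-enoyloxy]germacra-7(11),9-dien-12,6-olide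
Product: 24 (9Z,1S,4R,5R,6S,8S)-13-acetoxy-4,5-epoxy-1-hydroxy-8-[(2E)-2-methylbut-2-enoyloxy]germacra-7(11),9-dien-12,6-olide (CNP0222387.1)
Conditions: (R)-2-methyl-CBS-oxazaborolidine (20 mol %), catecholborane, toluene, −78 °C
Reagents that add atoms: none
Why: Corey–Bakshi–Shibata reduction; the α-methyl alkenyl carbon C10 acts as the large group and C2 as the small one, so the (R)-catalyst should deliver hydride to give the 1S carbinol, and catecholborane at low temperature leaves lactone, esters and epoxide alone.

## Compound list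

1 | 1,2:5,6-di-O-isopropylidene-α-D-glucofuranose | CC1(C)O[C@H]2O[C@@H]([C@H](O)[C@H]2O1)[C@H]1COC(C)(C)O1 | starting material
2 | 1,2:5,6-di-O-isopropylidene-α-D-ribo-hexofuranos-3-ulose | CC1(C)O[C@H]2O[C@@H](C(=O)[C@H]2O1)[C@H]1COC(C)(C)O1 | intermediate
3 | 3-deoxy-1,2:5,6-di-O-isopropylidene-3-C-methylidene-α-D-ribo-hexofuranose | CC1(C)O[C@H]2O[C@@H](C(=C)[C@H]2O1)[C@H]1COC(C)(C)O1 | intermediate
4 | 3-deoxy-1,2-O-isopropylidene-3-C-methylidene-α-D-ribo-hexofuranose (5,6-diol, not isolated) | CC1(C)O[C@H]2O[C@@H](C(=C)[C@H]2O1)[C@H](O)CO | intermediate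
5 | (3aR,5S,6aR)-2,2-dimethyl-6-methylidenetetrahydrofuro[2,3-d][1,3]dioxole-5-carbaldehyde | CC1(C)O[C@H]2O[C@@H](C(=C)[C@H]2O1)C=O | intermediate
6 | ethyl (2E)-2-methyl-3-[(3aR,5R,6aR)-2,2-dimethyl-6-methylidenetetrahydrofuro[2,3-d][1,3]dioxol-5-yl]prop-2-enoate | CC1(C)O[C@H]2O[C@@H](C(=C)[C@H]2O1)/C=C(\C)C(=O)OCC | intermediate
7 | (2E)-2-methyl-3-[(3aR,5R,6aR)-2,2-dimethyl-6-methylidenetetrahydrofuro[2,3-d][1,3]dioxol-5-yl]prop-2-en-1-ol | CC1(C)O[C@H]2O[C@@H](C(=C)[C@H]2O1)/C=C(\C)CO | intermediate
8 | (3R,5R)-5-[(1E)-3-hydroxy-2-methylprop-1-en-1-yl]-4-methylideneoxolane-2,3-diol (anomeric mixture) | OC1O[C@@H](C(=C)[C@H]1O)/C=C(\C)CO | intermediate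
9 | (3R,5R)-2,3-bis[(tert-butyldimethylsilyl)oxy]-5-[(1E)-3-[(tert-butyldimethylsilyl)oxy]-2-methylprop-1-en-1-yl]-4-methylideneoxolane (anomeric mixture) | CC(C)(C)[Si](C)(C)OC1O[C@@H](C(=C)[C@H]1O[Si](C)(C)C(C)(C)C)/C=C(\C)CO[Si](C)(C)C(C)(C)C | intermediate
10 | (3R,5R)-3-[(tert-butyldimethylsilyl)oxy]-5-[(1E)-3-hydroxy-2-methylprop-1-en-1-yl]-4-methylideneoxolan-2-ol (anomeric mixture) | OC1O[C@@H](C(=C)[C@H]1O[Si](C)(C)C(C)(C)C)/C=C(\C)CO | intermediate
11 | ethyl (2Z,4S,6R,7E)-4-[(tert-butyldimethylsilyl)oxy]-6,9-dihydroxy-2,8-dimethyl-5-methylidenenona-2,7-dienoate | OC/C(C)=C/[C@@H](O)C(=C)[C@@H](O[Si](C)(C)C(C)(C)C)/C=C(/C)C(=O)OCC | intermediate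
12 | (2Z,4S,6R,7E)-4-[(tert-butyldimethylsilyl)oxy]-6,9-dihydroxy-N-methoxy-N,2,8-trimethyl-5-methylidenenona-2,7-dienamide | OC/C(C)=C/[C@@H](O)C(=C)[C@@H](O[Si](C)(C)C(C)(C)C)/C=C(/C)C(=O)N(C)OC | intermediate
13 | tert-butyl (4Z,6S,8R,9E)-6-[(tert-butyldimethylsilyl)oxy]-8,11-dihydroxy-4,10-dimethyl-7-methylidene-3-oxoundeca-4,9-dienoate | OC/C(C)=C/[C@@H](O)C(=C)[C@@H](O[Si](C)(C)C(C)(C)C)/C=C(/C)C(=O)CC(=O)OC(C)(C)C | intermediate
14 | (4Z,6S,8R,9E)-6-[(tert-butyldimethylsilyl)oxy]-8,11-dihydroxy-4,10-dimethyl-7-methylideneundeca-1,4,9-triene-1,3-dione (acylketene, not isolated) | OC/C(C)=C/[C@@H](O)C(=C)[C@@H](O[Si](C)(C)C(C)(C)C)/C=C(/C)C(=O)C=C=O | intermediate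
15 | (5Z,7S,9R,10E)-7-[(tert-butyldimethylsilyl)oxy]-9-hydroxy-5,11-dimethyl-8-methylidene-1-oxacyclododeca-5,10-diene-2,4-dione | CC(C)(C)[Si](C)(C)O[C@H]1/C=C(/C)C(=O)CC(=O)OC/C(C)=C/[C@@H](O)C1=C | intermediate
16 | (2Z,4S,6R,7E)-4-[(tert-butyldimethylsilyl)oxy]-6-hydroxy-2,8-dimethyl-5-methylidenecyclodeca-2,7-dien-1-one | CC(C)(C)[Si](C)(C)O[C@H]1/C=C(/C)C(=O)CC/C(C)=C/[C@@H](O)C1=C | intermediate
17 | 2-(bromomethyl)prop-2-enoic acid | OC(=O)C(=C)CBr | starting material
18 | 2-[(acetyloxy)methyl]prop-2-enoic acid | CC(=O)OCC(=C)C(O)=O | intermediate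
19 | (1R,2E,7Z,9S)-9-[(tert-butyldimethylsilyl)oxy]-3,7-dimethyl-10-methylidene-6-oxocyclodeca-2,7-dien-1-yl 2-[(acetyloxy)methyl]prop-2-enoate | CC(C)(C)[Si](C)(C)O[C@H]1/C=C(/C)C(=O)CC/C(C)=C/[C@@H](OC(=O)C(=C)COC(C)=O)C1=C | intermediate
20 | (4E,9Z,6R,8S)-13-acetoxy-8-[(tert-butyldimethylsilyl)oxy]-1-oxogermacra-4,7(11),9-trien-12,6-olide | CC(C)(C)[Si](C)(C)O[C@H]1/C=C(/C)C(=O)CC/C(C)=C/[C@H]2OC(=O)C(COC(C)=O)=C12 | intermediate
21 | (4E,9Z,6R,8S)-13-acetoxy-8-hydroxy-1-oxogermacra-4,7(11),9-trien-12,6-olide | O[C@H]1/C=C(/C)C(=O)CC/C(C)=C/[C@H]2OC(=O)C(COC(C)=O)=C12 | intermediate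
22 | (4E,9Z,6R,8S)-13-acetoxy-1-oxo-8-[(2E)-2-methylbut-2-enoyloxy]germacra-4,7(11),9-trien-12,6-olide | C/C=C(\C)C(=O)O[C@H]1/C=C(/C)C(=O)CC/C(C)=C/[C@H]2OC(=O)C(COC(C)=O)=C12 | intermediate
23 | (9Z,4R,5R,6S,8S)-13-acetoxy-4,5-epoxy-1-oxo-8-[(2E)-2-methylbut-2-enoyloxy]germacra-7(11),9-dien-12,6-olide | C/C=C(\C)C(=O)O[C@H]1/C=C(/C)C(=O)CC[C@@]2(C)O[C@@H]2[C@H]2OC(=O)C(COC(C)=O)=C12 | intermediate
24 | (9Z,1S,4R,5R,6S,8S)-13-acetoxy-4,5-epoxy-1-hydroxy-8-[(2E)-2-methylbut-2-enoyloxy]germacra-7(11),9-dien-12,6-olide (CNP0222387.1) | C/C=C(\C)C(=O)O[C@H]1/C=C(/C)[C@@H](O)CC[C@@]2(C)O[C@@H]2[C@H]2OC(=O)C(COC(C)=O)=C12 | target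

## Step count and least certain steps

Total: 20 steps. Longest linear sequence: 19 steps (steps 1–13 and 15–20, from 1); step 14 is a one-step branch to 18.

**Step 13 (key step, proposed new method).** Most likely to go wrong: the palladium enolate is protonated and the allyl unit is lost as a diene by β-hydride elimination; the ring closes at C5 in the eight-membered mode; or two ion pairs combine to a dimer, because the ten-membered transition state is strained. The fallback uses known chemistry and sets out from 13. The primary C3 hydroxyl is converted selectively (methyl chloroformate, pyridine, −20 °C) into the allyl methyl carbonate F1. Pd(PPh3)4 at high dilution then effects a neutral intramolecular Tsuji–Trost alkylation, in which the methoxide released deprotonates the β-keto ester, to give the ten-membered tert-butyl β-keto ester F2. Heating F2 in wet dioxane removes the tert-butyl ester and the carboxyl group through the acylketene and the β-keto acid, and the route is rejoined at 16.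

**Step 16.** Most likely to go wrong: the catalyst fails to load onto or turn over at the hindered methylidene between C6 and C8, so that decomposition and alkene isomerisation overtake formation of the tetrasubstituted alkene. The fallback sets out from 16. Esterification with acrylic acid gives the acrylate F3. Its ring-closing metathesis has to form only a trisubstituted alkene and gives the C11-unsubstituted butenolide F4. Iodination at C11 (I2, pyridine) gives the iodobutenolide F5. Stille coupling with Bu3SnCH2OH and Pd(PPh3)4 gives the C13 alcohol F6, and acetylation (Ac2O, pyridine) rejoins the route at 20.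

**Step 9.** Most likely to go wrong: slow opening of the lactolate at low temperature; conjugate addition of the liberated C6 alkoxide to the new enoate (five-membered ether formation); O-to-O silyl migration from O8; and loss of Z selectivity on warming. The fallback sets out from 10. Stork–Zhao olefination with Ph3P=C(I)CH3 gives the (Z)-iodoalkene F7, which is not a conjugate acceptor. Palladium-catalysed ethoxycarbonylation (PdCl2(PPh3)2, CO, EtOH, Et3N) with retention of geometry rejoins the route at 11.

**Step 19.** Most likely to go wrong: poor facial selectivity if ring A populates a conformer in which the C6 oxygen, not C6–H, lies in the plane of the C4=C5 olefin. The fallback sets out from 22 and replaces substrate control by reagent control: a Shi epoxidation with the enantiomer of the fructose-derived ketone catalyst matched to the 4R,5R face and KHSO5 in buffered MeCN/water. It rejoins the route at 23 and makes no new compound.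

**Step 20.** Most likely to go wrong: weak discrimination between the two ring-bound flanks of the C1 ketone, giving the C1 epimer, or slow reduction of the hindered enone. The fallback sets out from 23 and uses an enzymatic ketoreductase with cofactor recycling at neutral pH, screened for the 1S alcohol. It rejoins the route at 24 and makes no new compound.

## Further compounds

F1 | step 13 | tert-butyl (4Z,6S,8R,9E)-6-[(tert-butyldimethylsilyl)oxy]-8-hydroxy-11-[(methoxycarbonyl)oxy]-4,10-dimethyl-7-methylidene-3-oxoundeca-4,9-dienoate | COC(=O)OC/C(C)=C/[C@@H](O)C(=C)[C@@H](O[Si](C)(C)C(C)(C)C)/C=C(/C)C(=O)CC(=O)OC(C)(C)C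
F2 | step 13 | tert-butyl (3Z,5S,7R,8E)-5-[(tert-butyldimethylsilyl)oxy]-7-hydroxy-3,9-dimethyl-6-methylidene-2-oxocyclodeca-3,8-diene-1-carboxylate (mixture at C1 of the ring) | CC(C)(C)[Si](C)(C)O[C@H]1/C=C(/C)C(=O)C(C(=O)OC(C)(C)C)C/C(C)=C/[C@@H](O)C1=C
F3 | step 16 | (1R,2E,7Z,9S)-9-[(tert-butyldimethylsilyl)oxy]-3,7-dimethyl-10-methylidene-6-oxocyclodeca-2,7-dien-1-yl prop-2-enoate | CC(C)(C)[Si](C)(C)O[C@H]1/C=C(/C)C(=O)CC/C(C)=C/[C@@H](OC(=O)C=C)C1=C
F4 | step 16 | (4E,9Z,6R,8S)-8-[(tert-butyldimethylsilyl)oxy]-1-oxo-13-norgermacra-4,7(11),9-trien-12,6-olide | CC(C)(C)[Si](C)(C)O[C@H]1/C=C(/C)C(=O)CC/C(C)=C/[C@H]2OC(=O)C=C12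
F5 | step 16 | (4E,9Z,6R,8S)-8-[(tert-butyldimethylsilyl)oxy]-11-iodo-1-oxo-13-norgermacra-4,7(11),9-trien-12,6-olide | CC(C)(C)[Si](C)(C)O[C@H]1/C=C(/C)C(=O)CC/C(C)=C/[C@H]2OC(=O)C(I)=C12
F6 | step 16 | (4E,9Z,6R,8S)-8-[(tert-butyldimethylsilyl)oxy]-13-hydroxy-1-oxogermacra-4,7(11),9-trien-12,6-olide | CC(C)(C)[Si](C)(C)O[C@H]1/C=C(/C)C(=O)CC/C(C)=C/[C@H]2OC(=O)C(CO)=C12
F7 | step 9 | (2E,4R,6S,7Z)-6-[(tert-butyldimethylsilyl)oxy]-8-iodo-2-methyl-5-methylidenenona-2,7-diene-1,4-diol | OC/C(C)=C/[C@@H](O)C(=C)[C@@H](O[Si](C)(C)C(C)(C)C)/C=C(/C)I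
F0 | step 19 | none | none
F0 | step 20 | none | none
A1 | alternative 1 | seco-diene: 13-acetoxy-1-[(tert-butyldimethylsilyl)oxy]-4,5-epoxy-8-tigloyloxy-9,10-seco-germacra-7(11),9,10(seco)-trien-12,6-olide (C8 vinyl carbinol tiglate, C10 isopropenyl) | C=C(C)[C@@H](O[Si](C)(C)C(C)(C)C)CC[C@@]1(C)O[C@@H]1[C@H]1OC(=O)C(COC(C)=O)=C1[C@@H](OC(=O)/C(C)=C/C)C=C
A2 | alternative 1 | 1-O-(tert-butyldimethylsilyl) ether of the target | C/C=C(\C)C(=O)O[C@H]1/C=C(/C)[C@@H](O[Si](C)(C)C(C)(C)C)CC[C@@]2(C)O[C@@H]2[C@H]2OC(=O)C(COC(C)=O)=C12
A3 | alternative 2 | acyclic (Z)-β-iodo enoate epoxy-aldehyde (C6 aldehyde, C7 iodide, methyl ester at C12, C1 silyl ether, C8 tiglate) | O=C[C@H]1O[C@]1(C)CC[C@H](O[Si](C)(C)C(C)(C)C)/C(C)=C\[C@H](OC(=O)/C(C)=C/C)/C(I)=C(\COC(C)=O)C(=O)OC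
A4 | alternative 3 | thirteen-membered ether with O bridging C8 and C13, C11≡C7 alkyne, 4E and 9Z alkenes, C1 and C6 silyl ethers | O1CC#C[C@H](O[Si](C)(C)C(C)(C)C)/C=C(\C)CC[C@H](O[Si](C)(C)C(C)(C)C)/C(C)=C\C1
A5 | alternative 3 | ten-membered allenyl carbinol (C8 hydroxyl, C7=C11=C13H2 allene, C1 and C6 silyl ethers) | O[C@H]1/C=C(/C)[C@@H](O[Si](C)(C)C(C)(C)C)CC/C(C)=C/[C@@H](O[Si](C)(C)C(C)(C)C)C1=C=C
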